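The constants used here are those of an exercise.

A catalyst here gives about 42.1 turnovers before the capture agent takes it. Call this N, the turnover number, the product made per catalyst lost.

substrate 0.13 M; capture agent 0.0130 M; free catalyst 2.6 mM

    catalyst intermediate A + capture agent → trapped intermediate (k1 = 0.73 M⁻¹ s⁻¹)
    substrate + free catalyst ⇌ catalyst intermediate A (K2 = 9.3 M⁻¹, k2 = 3.3 M⁻¹ s⁻¹)
    catalyst intermediate B → free catalyst + product (k3 = 2.4 s⁻¹)
    catalyst intermediate A ⇌ catalyst intermediate B (K4 = 13, k4 = 0.40 s⁻¹)

1. apparent order in free catalyst when 30% of the substrate are converted (percent change of the rate of making product for one percent more free catalyst charged)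

Read the rates per catalyst form, from the fastest down:

- Catalyst intermediate B gives product at 140 min⁻¹, faster than the 24 min⁻¹ at which it forms, so you find little of it.
- Free catalyst binds substrate at 26 min⁻¹ with substrate as charged, and catalyst intermediate A moves on to catalyst intermediate B at 24 min⁻¹, so the round turns many times per capture.
- Capture of catalyst intermediate A is the slowest rung, at 0.57 min⁻¹.

Catalyst intermediate A has three exits: back to free catalyst and substrate at 21.3 min⁻¹, on to catalyst intermediate B at 24 min⁻¹, and capture at 0.57 min⁻¹. The way back returns the catalyst to the round with neither product made nor catalyst lost, so it drops out of N, and the ratio of the other two exits gives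

N = 24 min⁻¹ / 0.57 min⁻¹ = 42.1

I hold N at its charged value, since the catalyst charged can use at most 20.0% of the capture agent.

Now work with the fraction left. Each lost catalyst costs N plus one substrate, one of them held inside the trapped intermediate, so reaching 30% conversion costs

lost catalyst = 0.904 mM

That loss does not scale with the charge, while the rate follows the working catalyst, charge minus loss. So the fraction left and the order are

f = 1 − lost / charge = 0.652

order = 1 / f = 1.53

The forecast also says 1.5, on the ground that “Rate scales with the surviving catalyst”.

The flask gives 1.5. At 2.00 min this flask already holds 28.8% of its catalyst as trapped intermediate, with product at 24.7% of the substrate. Now use N for the end of the run. At charged capture agent, N allows product of 84.3% of the substrate charged. Capture agent falls to 80.1% of its charge, so taking its mean level raises N to 46.8 and the allowance to 93.6%. At 200 min the flask holds product at 92.4%, with trapped intermediate at 99.6% of the catalyst.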